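**Plan**

- Retrosynthetic cuts, in order: the three O–Si bonds; the two side-chain alkenes (prenyl from allyl plus 2-methylbut-2-ene); C2–C3 of ring C, which leads back to a 2-aryl-4-methylene-4H-1,3-benzodioxine; the exocyclic C=CH2 (from a lactone C=O); the two acetal C–O bonds (ring A salicylic acid plus ring B benzaldehyde); each aryl–allyl bond (from an allyl aryl ether by Claisen rearrangement).
- Enabling feature: ring C (O1–C2–C3–C4(=O)–C4a–C8a) is a 2-aryl-tetrahydropyran-4-one fused to ring A. It is the C-bonded isomer of a cyclic enol acetal in which C2 sits between O1 and the enol oxygen on C4, so a shift of C2 from that oxygen to C3 builds ring C.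
- Forward order: the ring A acid and the ring B aldehyde (four steps each) are condensed to the benzodioxinone (first ring closure), the carbonyl is methylenated, the dioxine ring is rearranged into ring C, the allyl groups are turned into prenyl groups, and the silyl ethers are removed.
- Stereochemistry: C2 is the only stereocentre. It is created in the rearrangement from a racemic acetal, and the chiral counteranion of the acid imposes the (S) configuration; all later steps are neutral or buffered.

Key step: step 11

Assumption: both prenyl groups are carried as allyl groups through the acid-mediated steps and completed by cross-metathesis afterwards, because a terminal alkene is a much poorer partner for the benzylic oxocarbenium ion than a trisubstituted one. The catalyst antipode that leads to (2S) has to be found by experiment.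

TBS = tert-butyldimethylsilyl; TBSO = tert-butyldimethylsilyloxy.

**Route**

Step 1
Reactants: 1 2,4,6-trihydroxybenzaldehyde
Product: 2 2-hydroxy-4,6-bis(TBSO)benzaldehyde
Conditions: TBSCl (2.1 equiv), imidazole, DMF/CH2Cl2, 0 °C
Reagents that add atoms: tert-butyldimethylsilyl chloride, CC(C)(C)[Si](C)(C)Cl
Why: Phenol silylation takes the para-hydroxyl and one ortho-hydroxyl, while the last ortho-hydroxyl is held in the hydrogen bond to the formyl oxygen and should stay free with two equivalents of TBSCl.

Step 2
Reactants: 2 2-hydroxy-4,6-bis(TBSO)benzaldehyde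
Product: 3 2-(allyloxy)-4,6-bis(TBSO)benzaldehyde
Conditions: allyl alcohol, PPh3, DIAD, THF, 0 °C to rt
Reagents that add atoms: allyl alcohol, C=CCO
Why: Mitsunobu etherification alkylates the acidic, hydrogen-bonded phenol under neutral conditions, avoiding the carbonate bases that would strip the aryl silyl ether para to the formyl group.

Step 3
Reactants: 3 2-(allyloxy)-4,6-bis(TBSO)benzaldehyde
Product: 4 3-allyl-2-hydroxy-4,6-bis(TBSO)benzaldehyde
Conditions: 1,2-dichlorobenzene, 180 °C, sealed tube, Ar
Reagents that add atoms: none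
Why: Aromatic Claisen rearrangement delivers the allyl group to C3, the only free position ortho to the ether oxygen, and tautomerisation restores the phenol next to the new side chain, which fixes the later 8-position of the flavanone.

Step 4
Reactants: 4 3-allyl-2-hydroxy-4,6-bis(TBSO)benzaldehyde
Product: 5 3-allyl-2-hydroxy-4,6-bis(TBSO)benzoic acid
Conditions: NaClO2, NaH2PO4, 2-methylbut-2-ene (excess), t-BuOH/THF/H2O, 0 °C; used without storage
Reagents that add atoms: sodium chlorite NaClO2, [Na+].[O-]Cl=O
Why: Pinnick oxidation converts the aldehyde into the acid at mildly acidic pH that the silyl ethers tolerate, and the excess 2-methylbut-2-ene takes up hypochlorous acid before it can reach the terminal alkene or the electron-rich ring.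

Step 5
Reactants: 6 3,4-dihydroxybenzaldehyde
Product: 7 3-(allyloxy)-4-hydroxybenzaldehyde
Conditions: NaH (2.1 equiv), DMSO, 20 °C; allyl bromide (1.0 equiv); then 1 M HCl
Reagents that add atoms: allyl bromide, C=CCBr
Why: Regioselective Williamson alkylation of a catechol dianion: the 4-oxide is delocalised into the formyl group, so the single equivalent of allyl bromide should be taken by the more nucleophilic 3-oxide.

Step 6
Reactants: 7 3-(allyloxy)-4-hydroxybenzaldehyde
Product: 8 2-allyl-3,4-dihydroxybenzaldehyde
Conditions: N,N-diethylaniline, 200 °C, Ar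
Reagents that add atoms: none
Why: Aromatic Claisen rearrangement: with C4 occupied, the allyl group migrates to C2, the only open ortho position, as in the corresponding rearrangement of isovanillin allyl ether.

Step 7
Reactants: 8 2-allyl-3,4-dihydroxybenzaldehyde
Product: 9 2-allyl-4-hydroxy-3-methoxybenzaldehyde
Conditions: NaH (2.1 equiv), DMSO, 20 °C; MeI (1.0 equiv); then 1 M HCl
Reagents that add atoms: iodomethane, CI
Why: The same dianion principle (Williamson methylation) should direct one equivalent of iodomethane to the 3-oxide, the conjugated 4-oxide again being the weaker nucleophile.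

Step 8
Reactants: 9 2-allyl-4-hydroxy-3-methoxybenzaldehyde
Product: 10 2-allyl-4-(TBSO)-3-methoxybenzaldehyde
Conditions: TBSCl, imidazole, DMF, rt
Reagents that add atoms: tert-butyldimethylsilyl chloride, CC(C)(C)[Si](C)(C)Cl
Why: Standard silylation of the remaining acidic para-hydroxyl; no free neighbouring hydroxyl is left, so silyl migration cannot occur.

Step 9
Reactants: 5 3-allyl-2-hydroxy-4,6-bis(TBSO)benzoic acid; 10 2-allyl-4-(TBSO)-3-methoxybenzaldehyde
Product: 12 racemic 8-allyl-2-[2-allyl-4-(TBSO)-3-methoxyphenyl]-5,7-bis(TBSO)-4H-1,3-benzodioxin-4-one, via bis-trimethylsilyl salicylate 11 (not isolated)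
Conditions: HMDS, THF, 50 °C, then evaporation; 10, TMSOTf (10 mol%), CH2Cl2, −78 to −30 °C; pyridine quench; Et3N-deactivated silica
Reagents that add atoms: hexamethyldisilazane, C[Si](C)(C)N[Si](C)(C)C (its trimethylsilyl groups are held by intermediate 11 only and leave again)
Why: Noyori-type acetalisation as used for 1,3-dioxan-4-ones: TMSOTf activates the aldehyde toward the silyl ether and silyl ester of 11 with loss of hexamethyldisiloxane, and since the 2-OSiMe3 group is the only oxygen beside the carboxyl that can take part, O1 ends up next to the allyl-bearing carbon; the acetal centre forms as a racemate, which is of no consequence.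

Step 10
Reactants: 12 racemic 8-allyl-2-[2-allyl-4-(TBSO)-3-methoxyphenyl]-5,7-bis(TBSO)-4H-1,3-benzodioxin-4-one
Product: 13 racemic 8-allyl-2-[2-allyl-4-(TBSO)-3-methoxyphenyl]-5,7-bis(TBSO)-4-methylene-4H-1,3-benzodioxine
Conditions: Cp2TiMe2 (3 equiv), toluene/THF, 65 °C, dark; filtration through basic Al2O3
Reagents that add atoms: dimethyltitanocene Cp2TiMe2, [CH3-].[CH3-].[Ti+4].c1cc[cH-]c1.c1cc[cH-]c1
Why: Petasis methylenation: Cp2Ti=CH2 formed on heating adds [2+2] to the lactone carbonyl and cycloreverts to the enol ether under non-acidic conditions that spare the acetal, the silyl ethers and the terminal alkenes; the 5-silyloxy group lies in the plane of the flat bicycle and leaves both carbonyl faces open.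

Step 11
Reactants: 13 racemic 8-allyl-2-[2-allyl-4-(TBSO)-3-methoxyphenyl]-5,7-bis(TBSO)-4-methylene-4H-1,3-benzodioxine
Product: 14 (2S)-8-allyl-2-[2-allyl-4-(TBSO)-3-methoxyphenyl]-5,7-bis(TBSO)chroman-4-one
Conditions: IDPi Brønsted acid (BINOL-derived imidodiphosphorimidate, N-triflyl, 3,3'-aryl arms; 5 mol%; in the antipode that leads to (2S)-14), 5 Å MS, toluene, −60 °C; Et3N quench at −60 °C
Reagents that add atoms: none
Why: Proposed new method: the chiral acid protonates the enol-ether oxygen O3 and the acetal C2–O3 bond ionises to a contact ion pair of the chiral anion with the aryloxy carbenium ion ArCH=O1+ (stabilised by the para-silyloxy group of ring B), which carries the enol of the ring A acetophenone on the same arene; the enol carbon then adds to C2 and the proton returns to the anion, turning the acid over. The closest known reactions are the Me2AlCl-promoted Petasis–Ferrier rearrangement of 4-methylene-1,3-dioxanes to tetrahydropyran-4-ones, the chiral phosphoric acid aza-Petasis–Ferrier rearrangement, and counteranion-directed additions to oxocarbenium ions with IDPi acids. Ring C closes in a 6-endo-trig (enol-endo) mode, with O1, C2, C3, C4, C4a and C8a as ring members. C2 is the only new stereocentre; the old acetal centre is erased in the planar cation, so both enantiomers of 13 converge, and the confined anion decides which face of C2 is attacked. The step needs C- over O-recombination, which the irreversible C–C bond formation provides, and enol capture ahead of alkene (Prins) capture, which the substrate secures because the tethered enol is the only strong π-nucleophile within reach and both side chains are monosubstituted allyl groups.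

Step 12
Reactants: 14 (2S)-8-allyl-2-[2-allyl-4-(TBSO)-3-methoxyphenyl]-5,7-bis(TBSO)chroman-4-one
Product: 15 (2S)-2-[4-(TBSO)-3-methoxy-2-(3-methylbut-2-enyl)phenyl]-5,7-bis(TBSO)-8-(3-methylbut-2-enyl)chroman-4-one
Conditions: second-generation Grubbs catalyst RuCl2(=CHPh)(H2IMes)(PCy3) (2 × 5 mol%), 2-methylbut-2-ene/CH2Cl2 (1:1), 40 °C, sealed tube
Reagents that add atoms: 2-methylbut-2-ene, CC=C(C)C
Why: Olefin cross-metathesis of the two terminal alkenes with a large excess of 2-methylbut-2-ene gives the trisubstituted prenyl termini and propene, a standard allyl-to-prenyl conversion that touches neither the aryl ketone nor C2.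

Step 13
Reactants: 15 (2S)-2-[4-(TBSO)-3-methoxy-2-(3-methylbut-2-enyl)phenyl]-5,7-bis(TBSO)-8-(3-methylbut-2-enyl)chroman-4-one
Product: 16 (2S)-5,7-dihydroxy-2-[4-hydroxy-3-methoxy-2-(3-methylbut-2-enyl)phenyl]-8-(3-methylbut-2-enyl)chroman-4-one
Conditions: TBAF/AcOH (1:1, 3.5 equiv), THF, 0 °C
Reagents that add atoms: none
Why: Fluoride cleaves the three aryl silyl ethers, and the acetic acid buffer keeps the medium non-basic so that the 5-hydroxyflavanone does not open to the chalcone (retro-oxa-Michael) and C2 keeps its configuration.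

**Compound list**

1 | 2,4,6-trihydroxybenzaldehyde | O=Cc1c(O)cc(O)cc1O | starting material
2 | 2-hydroxy-4,6-bis(tert-butyldimethylsilyloxy)benzaldehyde | O=Cc1c(O)cc(O[Si](C)(C)C(C)(C)C)cc1O[Si](C)(C)C(C)(C)C | intermediate
3 | 2-(allyloxy)-4,6-bis(tert-butyldimethylsilyloxy)benzaldehyde | C=CCOc1cc(O[Si](C)(C)C(C)(C)C)cc(O[Si](C)(C)C(C)(C)C)c1C=O | intermediate
4 | 3-allyl-2-hydroxy-4,6-bis(tert-butyldimethylsilyloxy)benzaldehyde | O=Cc1c(O)c(CC=C)c(O[Si](C)(C)C(C)(C)C)cc1O[Si](C)(C)C(C)(C)C | intermediate
5 | 3-allyl-2-hydroxy-4,6-bis(tert-butyldimethylsilyloxy)benzoic acid | OC(=O)c1c(O)c(CC=C)c(O[Si](C)(C)C(C)(C)C)cc1O[Si](C)(C)C(C)(C)C | intermediate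
6 | 3,4-dihydroxybenzaldehyde | O=Cc1ccc(O)c(O)c1 | starting material
7 | 3-(allyloxy)-4-hydroxybenzaldehyde | O=Cc1ccc(O)c(OCC=C)c1 | intermediate
8 | 2-allyl-3,4-dihydroxybenzaldehyde | O=Cc1ccc(O)c(O)c1CC=C | intermediate
9 | 2-allyl-4-hydroxy-3-methoxybenzaldehyde | COc1c(O)ccc(C=O)c1CC=C | intermediate
10 | 2-allyl-4-(tert-butyldimethylsilyloxy)-3-methoxybenzaldehyde | COc1c(O[Si](C)(C)C(C)(C)C)ccc(C=O)c1CC=C | intermediate
11 | trimethylsilyl 3-allyl-4,6-bis(tert-butyldimethylsilyloxy)-2-(trimethylsilyloxy)benzoate | C=CCc1c(O[Si](C)(C)C)c(C(=O)O[Si](C)(C)C)c(O[Si](C)(C)C(C)(C)C)cc1O[Si](C)(C)C(C)(C)C | intermediate (not isolated)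
12 | racemic 8-allyl-2-[2-allyl-4-(tert-butyldimethylsilyloxy)-3-methoxyphenyl]-5,7-bis(tert-butyldimethylsilyloxy)-4H-1,3-benzodioxin-4-one | O=C1OC(c2ccc(O[Si](C)(C)C(C)(C)C)c(OC)c2CC=C)Oc2c(CC=C)c(O[Si](C)(C)C(C)(C)C)cc(O[Si](C)(C)C(C)(C)C)c12 | intermediate
13 | racemic 8-allyl-2-[2-allyl-4-(tert-butyldimethylsilyloxy)-3-methoxyphenyl]-5,7-bis(tert-butyldimethylsilyloxy)-4-methylene-4H-1,3-benzodioxine | C=C1OC(c2ccc(O[Si](C)(C)C(C)(C)C)c(OC)c2CC=C)Oc2c(CC=C)c(O[Si](C)(C)C(C)(C)C)cc(O[Si](C)(C)C(C)(C)C)c12 | intermediate
14 | (2S)-8-allyl-2-[2-allyl-4-(tert-butyldimethylsilyloxy)-3-methoxyphenyl]-5,7-bis(tert-butyldimethylsilyloxy)chroman-4-one | COc1c(O[Si](C)(C)C(C)(C)C)ccc([C@@H]2CC(=O)c3c(O[Si](C)(C)C(C)(C)C)cc(O[Si](C)(C)C(C)(C)C)c(CC=C)c3O2)c1CC=C | intermediate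
15 | (2S)-2-[4-(tert-butyldimethylsilyloxy)-3-methoxy-2-(3-methylbut-2-enyl)phenyl]-5,7-bis(tert-butyldimethylsilyloxy)-8-(3-methylbut-2-enyl)chroman-4-one | COc1c(O[Si](C)(C)C(C)(C)C)ccc([C@@H]2CC(=O)c3c(O[Si](C)(C)C(C)(C)C)cc(O[Si](C)(C)C(C)(C)C)c(CC=C(C)C)c3O2)c1CC=C(C)C | intermediate
16 | (2S)-5,7-dihydroxy-2-[4-hydroxy-3-methoxy-2-(3-methylbut-2-enyl)phenyl]-8-(3-methylbut-2-enyl)chroman-4-one (CNP0282226.1) | COc1c(O)ccc([C@@H]2CC(=O)c3c(O)cc(O)c(CC=C(C)C)c3O2)c1CC=C(C)C | target

**Step count**

Total: 13 steps. Longest linear sequence: 9 steps (steps 1–4 then 9–13, or steps 5–8 then 9–13).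

**Steps most likely to fail**

Step 11. The ion pair may collapse with poor facial discrimination, or the acid may protonate the enol ether at carbon so that the cation is lost to hydrolysis or arene alkylation. The fallback sets out from 13 and comes back at 14. Stoichiometric Me2AlCl in CH2Cl2 at −78 °C, the established Lewis-acid form of the Petasis–Ferrier rearrangement, should give racemic 8-allyl-2-[2-allyl-4-(TBSO)-3-methoxyphenyl]-5,7-bis(TBSO)chroman-4-one F1. Kinetic resolution of F1 by asymmetric transfer hydrogenation (RuCl[(R,R)-TsDPEN](p-cymene), HCO2H/Et3N, rt, stopped near half conversion) should reduce the (2R)-ketone to the cis-alcohol (2R,4R)-8-allyl-2-[2-allyl-4-(TBSO)-3-methoxyphenyl]-5,7-bis(TBSO)chroman-4-ol F2. The unreduced (2S)-ketone 14 is then recovered by chromatography.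

Step 9. Carbonyl activation of the hindered, electron-rich aldehyde may be slow, the silyl triflate may exchange aryl silyl ethers, or the acid may decarboxylate before ring closure. The fallback sets out from 10 and 5 and comes back at 12; it replaces direct condensation by acetal exchange on the unsilylated acid. Aldehyde 10 with HC(OMe)3 and catalytic PPTS in MeOH should give 2-allyl-4-(TBSO)-1-(dimethoxymethyl)-3-methoxybenzene F3, which ionises under mild protic acid. F3 and free acid 5 with catalytic PPTS in toluene at 40 °C over 5 Å MS (uptake of methanol) should then give 12.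

Step 7. Methylation may go to the wrong oxygen or to both, because the 3-oxide is now flanked by the allyl group. The fallback sets out from 8 and comes back at 9; it replaces dianion control by monoanion control with a temporary group. PMBCl, NaHCO3 and NaI in DMF at 40 °C should protect the more acidic 4-hydroxyl to give 2-allyl-3-hydroxy-4-(4-methoxybenzyloxy)benzaldehyde F4. MeI and K2CO3 in DMF then methylate the remaining 3-hydroxyl to give 2-allyl-3-methoxy-4-(4-methoxybenzyloxy)benzaldehyde F5. DDQ in CH2Cl2/H2O removes the PMB group to give 9.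

**Further compounds**

F1 | step 11 | racemic 8-allyl-2-[2-allyl-4-(tert-butyldimethylsilyloxy)-3-methoxyphenyl]-5,7-bis(tert-butyldimethylsilyloxy)chroman-4-one | COc1c(O[Si](C)(C)C(C)(C)C)ccc(C2CC(=O)c3c(O[Si](C)(C)C(C)(C)C)cc(O[Si](C)(C)C(C)(C)C)c(CC=C)c3O2)c1CC=C
F2 | step 11 | (2R,4R)-8-allyl-2-[2-allyl-4-(tert-butyldimethylsilyloxy)-3-methoxyphenyl]-5,7-bis(tert-butyldimethylsilyloxy)chroman-4-ol | COc1c(O[Si](C)(C)C(C)(C)C)ccc([C@H]2C[C@@H](O)c3c(O[Si](C)(C)C(C)(C)C)cc(O[Si](C)(C)C(C)(C)C)c(CC=C)c3O2)c1CC=C
F3 | step 9 | 2-allyl-4-(tert-butyldimethylsilyloxy)-1-(dimethoxymethyl)-3-methoxybenzene | COC(OC)c1ccc(O[Si](C)(C)C(C)(C)C)c(OC)c1CC=C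
F4 | step 7 | 2-allyl-3-hydroxy-4-(4-methoxybenzyloxy)benzaldehyde | O=Cc1ccc(OCc2ccc(OC)cc2)c(O)c1CC=C
F5 | step 7 | 2-allyl-3-methoxy-4-(4-methoxybenzyloxy)benzaldehyde | COc1c(OCc2ccc(OC)cc2)ccc(C=O)c1CC=C
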